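**Retrosynthetic overview**
- Feature: the ten ring carbons of the 5–7 bicycle (five ring C1–C5; seven ring C1, C5–C10) lie on one perimeter crossed only by C1–C5. The C9 ketone with its α-methyl carbon C8 is the retron of an oxy-Cope ring expansion.
- Late stage: remove the silyl groups, make C7=C8 by Saegusa–Ito oxidation, aroylate O4, and set the C6 carbinol by hydroxyl-directed reduction.
- C1–C5 is cut transannularly. A C5 enolate, released from a C4–C5-epoxy C6-ketone, adds to C1 of a ring-trans C10=C1 enone, so the five and seven rings form together and last.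
- The ten ring comes from the anionic oxy-Cope shift (C6–C7 made, C4–C9 cut) of a piperitone-derived cis-dialkenylcyclohexenol. Its vinyl terminus carries OTBS, so the C4 chirality is relayed to C6 and from there back into the C4–O bond.
- The six ring is bought as piperitone and its quaternary C4 is set by decarboxylative asymmetric allylation. Ring order: six, then ten, then five plus seven.

Key step: step 6

Numbering used throughout: five ring C1(Me)–C2–C3–C4(O, iPr)–C5(H); seven ring C1–C5–C6(O)–C7–C8(Me)–C9(=O)–C10.
Assumption: C8 lies next to the C9 ketone, is epimerisable and is erased in step 18, so it is drawn as one epimer (8R) without consequence. Racemic piperitone serves because its stereocentre is lost in step 1.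

**Step 1**
Reactants: 1 piperitone (racemic); 2 allyl chloroformate
Product: 4 allyl enol carbonate of piperitone (O-bound at C9; C9=C4 and C10=C1 double bonds), via lithium dienolate 3 (not isolated)
Conditions: LDA, THF, −78 °C; TMEDA, then 2, −78 → 0 °C
Reagents that add atoms: allyl chloroformate, C=CCOC(=O)Cl
Why: Kinetic deprotonation of an enone takes the α′ proton, here on the isopropyl-bearing C4, and the hindered carbon end of the cross-conjugated enolate leaves O-acylation (enol carbonate formation) as the fast path.

**Step 2**
Reactants: 4 allyl enol carbonate of piperitone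
Product: 5 (R)-6-allyl-6-isopropyl-3-methylcyclohex-2-en-1-one
Conditions: Pd2(dba)3 (cat.), (R)-t-Bu-PHOX (cat.), toluene, 25 °C
Reagents that add atoms: none
Why: In this decarboxylative asymmetric allylic alkylation (Tsuji allylation) zerovalent palladium ionises the carbonate, CO2 is lost, and the enolate, released only at C4, is allylated inside the chiral P,N-ligand pocket, which should set quaternary C4 as R, with the ligand antipode chosen by analogy with 2-alkylcyclohexanone enol carbonates.

**Step 3**
Reactants: 5 (R)-6-allyl-6-isopropyl-3-methylcyclohex-2-en-1-one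
Product: 7 2-[(1R)-4-methyl-2-oxo-1-(propan-2-yl)cyclohex-3-en-1-yl]acetaldehyde, via vicinal diol 6 (not isolated)
Conditions: OsO4 (cat.), NaIO4, 2,6-lutidine, dioxane/H2O, rt
Reagents that add atoms: osmium tetroxide (oxygen carrier), O=[Os](=O)(=O)=O; sodium periodate (terminal oxygen source), [Na+].[O-]I(=O)(=O)=O
Why: In the Lemieux–Johnson cleavage OsO4 attacks the electron-rich monosubstituted alkene far faster than the electron-poor enone alkene and periodate cuts diol 6, which trims allyl to the two-carbon C5–C6 unit without touching C4.

**Step 4**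
Reactants: 7 the keto aldehyde
Product: 8 (S)-6-[(E)-2-(tert-butyldimethylsilyloxy)ethenyl]-6-isopropyl-3-methylcyclohex-2-en-1-one
Conditions: TBSOTf (1.05 equiv), Et3N, CH2Cl2, −78 → 0 °C
Reagents that add atoms: tert-butyldimethylsilyl triflate, CC(C)(C)[Si](C)(C)OS(=O)(=O)C(F)(F)F
Why: Soft enolisation converts the more easily enolised aldehyde into its silyl enol ether, the quaternary C4 substituent disfavours the Z isomer while ammonium triflate allows E/Z equilibration, and residual Z isomer is removed by chromatography because this geometry decides the sense of chirality transfer in step 6.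

**Step 5**
Reactants: 8 the silyl enol ether ketone; 9 isopropenylmagnesium bromide
Product: 11 (1R,6S)-6-[(E)-2-(tert-butyldimethylsilyloxy)ethenyl]-3-methyl-1-(prop-1-en-2-yl)-6-(propan-2-yl)cyclohex-2-en-1-ol (the two alkenyl groups cis), via isopropenylcerium dichloride 10 (not isolated)
Conditions: CeCl3, THF; 9, −78 °C; then 8, −78 °C; aq. NH4Cl
Reagents that add atoms: isopropenylmagnesium bromide, CC(=C)[Mg]Br
Why: 1,2-Addition of a weakly basic organocerium reagent to a hindered, enolisable enone should occur anti to isopropyl and give the cis-dialkenyl carbinol (C9 R), and the C9 epimer is carried along because C9 becomes the ketone carbon in step 6.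

**Step 6**
Reactants: 11 the cis-dialkenyl carbinol
Product: 14 (2Z,6E,8S,10R)-8-(tert-butyldimethylsilyloxy)-3,10-dimethyl-6-(propan-2-yl)cyclodeca-2,6-dien-1-one (both ring alkenes ring-cis; ring positions 1, 2, 3, 6, 7, 8, 10 are C9, C10, C1, C4, C5, C6, C8), via potassium alkoxide 12 (not isolated), via potassium dienolate 13 (not isolated)
Conditions: KH, 18-crown-6, THF, 0 → 40 °C; then AcOH, −78 °C
Reagents that add atoms: none
Why: Deprotonation gives alkoxide 12, whose oxyanion weakens the C4–C9 bond and drives a concerted suprafacial [3,3] shift (anionic oxy-Cope rearrangement of a 1,2-dialkenylcyclohexenol, the known four-atom expansion to cyclodecenones) in which C6–C7 forms as C4–C9 breaks, and dienolate 13 is protonated at C8 on quenching. The ten-membered ring is closed by ring expansion, the termini of the isopropenyl and oxyvinyl groups bonding across a six-centre array while the opposite six-ring bond is cut, so no end-to-end cyclisation is involved. C6 is set by chirality transfer, because C7 must bond to the face of the C4–C5–C6 unit from which C9 departs and the E enol ether keeps OTBS pseudo-equatorial, so the S quaternary centre should give 6S together with the ring-cis alkene; C8 is set by peripheral protonation of 13, is epimerisable and is erased in step 18. The cis carbinol can reach bonding distance through a chair array with isopropyl pseudo-equatorial and C3 pseudo-axial, or through the related boat, and both give the ring-cis C4=C5 alkene with isopropyl trans to C6, while the cyclohexene alkene stays ring-cis as the C10=C1 enone. The selectivity needed is reaction through the isopropenyl/oxyvinyl pair and not the ring-alkene/oxyvinyl pair, which the half-chair secures because C1 cannot reach C6, together with retention of the enol ether geometry. Leakage to the ring-trans C4=C5 alkene is harmless, because that isomer carries the opposite C6 configuration and step 8 then places oxygen on the same face of C4.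

**Step 7**
Reactants: 14 the ten-membered silyloxy dienone
Product: 15 (2Z,6E,8S,10R)-8-hydroxy-3,10-dimethyl-6-(propan-2-yl)cyclodeca-2,6-dien-1-one
Conditions: TBAF, AcOH, THF, 0 °C → rt
Reagents that add atoms: none
Why: Fluoride desilylation buffered with acetic acid frees the C6 allylic alcohol without exposing the enone or C8 to base.

**Step 8**
Reactants: 15 the allylic alcohol
Product: 16 the C4–C5 epoxide of 15 (4R,5R,6S in the route numbering; C3 and C6 cis on the oxirane; enone still ring-cis)
Conditions: VO(acac)2 (cat.), t-BuOOH, CH2Cl2, 0 °C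
Reagents that add atoms: tert-butyl hydroperoxide, CC(C)(C)OO
Why: In this vanadium-catalysed hydroxyl-directed epoxidation allylic 1,3-strain (C3 cis to C6) holds H6 in the alkene plane with C7 on the inner and O6 on the outer face, so oxygen should reach the peripheral face of C4=C5, opposite to the face from which C9 left, which sets C4 as R and leaves the enone alkene untouched.

**Step 9**
Reactants: 16 the ring-cis enone epoxy alcohol
Product: 17 the ring-trans (E) C10=C1 enone isomer of 16
Conditions: hν (350 nm), benzene, rt; unchanged 16 separated and recycled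
Reagents that add atoms: none
Why: Photochemical Z to E isomerisation of a medium-ring enone through its twisted excited state is run after C4=C5 is gone so that no transannular [2+2] partner remains, and it is needed because a ring-cis enone can only fold with C10 over C6 (cis fusion).

**Step 10**
Reactants: 17 the ring-trans enone epoxy alcohol
Product: 18 the ten-membered C4–C5-epoxy-6,9-dione (ring-trans enone)
Conditions: Dess–Martin periodinane, CH2Cl2, 0 °C → rt
Reagents that add atoms: none
Why: Dess–Martin oxidation of the secondary alcohol under near-neutral conditions gives the α,β-epoxy ketone without opening the oxirane, the C6 centre having completed its relay and being rebuilt in step 12.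

**Step 11**
Reactants: 18 the epoxy dione
Product: 21 trans-fused 4-hydroxy-4-isopropyl-1,8-dimethylbicyclo[5.3.0]decane-6,9-dione (route numbering; C1 methyl and O4 on one face, H5 and isopropyl on the other), via monocyclic samarium enolate 19 (not isolated), via bicyclic samarium enolate 20 (not isolated)
Conditions: SmI2 (2.2 equiv), THF, −78 → −20 °C, no proton source; then AcOH, −78 °C
Reagents that add atoms: none
Why: Proposed new method: two electrons from SmI2 cleave the Cα–O bond of the α,β-epoxy ketone (the known reduction of such ketones to β-hydroxy ketones passes through the same trivalent samarium enolate), and without a proton source enolate 19 should add across the ring to C1 of the strained ring-trans enone in a 5-exo closure with the enolate exocyclic to the new five ring (closest known types: intramolecular and transannular Michael additions of metal enolates); samarium chelated between O4 and O6 fixes the enolate with C7 trans to C4 and puts C3 and isopropyl on opposite faces, so C1, tethered through C2–C3, bonds on the C3 face (H5 anti to O4), and the ring-trans enone closes through a chair-like seven-ring array that places the C1 methyl anti to H5 (trans fusion, C1 R).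

**Step 12**
Reactants: 21 the hydroxy dione
Product: 22 the 4,6-diol-9-one (1R,4R,5S,6S; C6–OH cis to H5)
Conditions: Me4NBH(OAc)3, MeCN/AcOH, −30 °C
Reagents that add atoms: none
Why: In the Evans–Saksena reduction the C4 hydroxyl exchanges onto boron and hydride is delivered through a chair-like six-membered array to the face of the C6 ketone turned towards O4, giving the 1,3-anti diol (C6 S), while the acidic medium spares the epimerisable C5 and the C9 ketone, which has no neighbouring hydroxyl, is not reduced.

**Step 13**
Reactants: 22 the diol
Product: 23 the C6 triethylsilyl ether of 22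
Conditions: TESCl, imidazole, DMF, 0 °C
Reagents that add atoms: chlorotriethylsilane, CC[Si](Cl)(CC)CC
Why: Selective silylation works because the secondary C6 hydroxyl reacts readily and the hindered tertiary C4 hydroxyl does not.

**Step 14**
Reactants: 24 4-hydroxybenzoic acid
Product: 25 tert-butyldimethylsilyl 4-(tert-butyldimethylsilyloxy)benzoate
Conditions: TBSCl (2.2 equiv), imidazole, DMF, rt
Reagents that add atoms: tert-butyldimethylsilyl chloride, CC(C)(C)[Si](C)(C)Cl
Why: Exhaustive silylation covers phenol and acid in one operation.

**Step 15**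
Reactants: 25 the bis-silyl derivative
Product: 26 4-(tert-butyldimethylsilyloxy)benzoyl chloride
Conditions: (COCl)2, DMF (cat.), CH2Cl2, 0 °C → rt
Reagents that add atoms: oxalyl chloride, ClC(=O)C(=O)Cl
Why: Silyl esters are converted directly into acid chlorides by oxalyl chloride and catalytic DMF (Vilsmeier-type chloride transfer) under neutral conditions, so the aryl silyl ether survives.

**Step 16**
Reactants: 23 the C6 TES ether; 26 the acid chloride
Product: 28 the C4 4-(tert-butyldimethylsilyloxy)benzoate of 23, via aroyl triflate 27 (not isolated)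
Conditions: 26, AgOTf, CH2Cl2, −78 °C; then 23, pyridine, −78 → 0 °C
Reagents that add atoms: 4-(tert-butyldimethylsilyloxy)benzoyl chloride, ClC(=O)c1ccc(O[Si](C)(C)C(C)(C)C)cc1
Why: Acylation with a mixed carboxylic–triflic anhydride, a reagent class known to esterify tertiary and other hindered hydroxyls at low temperature, touches no stereocentre, and the cold buffered medium avoids ionisation of the tertiary ester.

**Step 17**
Reactants: 28 the keto ester
Product: 29 the C8=C9 trimethylsilyl enol ether of 28
Conditions: TMSOTf, Et3N, CH2Cl2, 0 °C → rt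
Reagents that add atoms: trimethylsilyl triflate, C[Si](C)(C)OS(=O)(=O)C(F)(F)F
Why: Silyl enol ether formation under equilibrating conditions favours the tetrasubstituted C8=C9 isomer, and the C9=C10 isomer is harmless because C1 carries no hydrogen, so it returns to 28 after step 18.

**Step 18**
Reactants: 29 the silyl enol ether
Product: 30 the bis-silylated target (C7=C8 enone)
Conditions: Pd(OAc)2 (1.0 equiv), MeCN, rt → 40 °C
Reagents that add atoms: none
Why: In the Saegusa–Ito oxidation divalent palladium takes the place of silicon and syn β-hydride elimination of a ring C7 hydrogen should give the conjugated endocyclic enone, which removes the C8 stereocentre.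

**Step 19**
Reactants: 30 the bis-silylated target
Product: 31 CNP0153637.1 (1R,4R,5S,6S in the route numbering)
Conditions: HF·pyridine, THF/pyridine, 0 °C
Reagents that add atoms: none
Why: Acidic fluoride removes the alkyl TES and aryl TBS ethers together without forming a C6 alkoxide, which avoids O4 to O6 acyl migration.

**Compound list**
1 | piperitone | CC1=CC(=O)C(CC1)C(C)C | starting material
2 | allyl chloroformate | C=CCOC(=O)Cl | starting material
3 | lithium cross-conjugated dienolate of piperitone | [Li+].CC1=CC([O-])=C(C(C)C)CC1 | intermediate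
4 | allyl enol carbonate of piperitone | CC1=CC(OC(=O)OCC=C)=C(C(C)C)CC1 | intermediate
5 | (R)-6-allyl-6-isopropyl-3-methylcyclohex-2-en-1-one | CC1=CC(=O)[C@](CC=C)(C(C)C)CC1 | intermediate
6 | 2,3-dihydroxypropyl analogue of 5 (both carbinol epimers) | CC1=CC(=O)[C@](CC(O)CO)(C(C)C)CC1 | intermediate
7 | 2-[(1R)-4-methyl-2-oxo-1-(propan-2-yl)cyclohex-3-en-1-yl]acetaldehyde | CC1=CC(=O)[C@](CC=O)(C(C)C)CC1 | intermediate
8 | (S)-6-[(E)-2-(TBSO)ethenyl]-6-isopropyl-3-methylcyclohex-2-en-1-one | CC1=CC(=O)[C@](/C=C/O[Si](C)(C)C(C)(C)C)(C(C)C)CC1 | intermediate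
9 | isopropenylmagnesium bromide | CC(=C)[Mg]Br | starting material
10 | isopropenylcerium dichloride | CC(=C)[Ce](Cl)Cl | intermediate
11 | (1R,6S) cis-dialkenyl carbinol, oxy-Cope precursor | CC1=C[C@@](O)(C(C)=C)[C@](/C=C/O[Si](C)(C)C(C)(C)C)(C(C)C)CC1 | intermediate
12 | potassium alkoxide of 11 | [K+].CC1=C[C@@]([O-])(C(C)=C)[C@](/C=C/O[Si](C)(C)C(C)(C)C)(C(C)C)CC1 | intermediate
13 | ten-membered potassium dienolate (C8=C9 geometry left open, lost on protonation) | [K+].CC=1C[C@H](O[Si](C)(C)C(C)(C)C)/C=C(C(C)C)\CC/C(C)=C\C=1[O-] | intermediate
14 | (2Z,6E,8S,10R)-8-(TBSO)-3,10-dimethyl-6-(propan-2-yl)cyclodeca-2,6-dien-1-one | C[C@@H]1C[C@H](O[Si](C)(C)C(C)(C)C)/C=C(C(C)C)\CC/C(C)=C\C1=O | intermediate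
15 | (2Z,6E,8S,10R)-8-hydroxy-3,10-dimethyl-6-(propan-2-yl)cyclodeca-2,6-dien-1-one | C[C@@H]1C[C@H](O)/C=C(C(C)C)\CC/C(C)=C\C1=O | intermediate
16 | C4–C5 epoxy alcohol, ring-cis enone | C[C@@H]1C[C@H](O)[C@H]2O[C@@]2(C(C)C)CC/C(C)=C\C1=O | intermediate
17 | C4–C5 epoxy alcohol, ring-trans enone | C[C@@H]1C[C@H](O)[C@H]2O[C@@]2(C(C)C)CC/C(C)=C/C1=O | intermediate
18 | C4–C5-epoxy-6,9-dione, ring-trans enone | C[C@@H]1CC(=O)[C@H]2O[C@@]2(C(C)C)CC/C(C)=C/C1=O | intermediate
19 | monocyclic samarium enolate/alkoxide | C[C@@H]1C/C(O[Sm](I)I)=C/[C@](O[Sm](I)I)(C(C)C)CC/C(C)=C/C1=O | intermediate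
20 | bicyclic samarium enolate/alkoxide | C[C@@H]1CC(=O)[C@@H]2[C@](C)(CC[C@@]2(O[Sm](I)I)C(C)C)C=C1O[Sm](I)I | intermediate
21 | trans-fused 4-hydroxy-6,9-dione | C[C@@H]1CC(=O)[C@@H]2[C@](C)(CC[C@@]2(O)C(C)C)CC1=O | intermediate
22 | 4,6-diol-9-one | C[C@@H]1C[C@H](O)[C@@H]2[C@](C)(CC[C@@]2(O)C(C)C)CC1=O | intermediate
23 | C6 TES ether of 22 | C[C@@H]1C[C@H](O[Si](CC)(CC)CC)[C@@H]2[C@](C)(CC[C@@]2(O)C(C)C)CC1=O | intermediate
24 | 4-hydroxybenzoic acid | OC(=O)c1ccc(O)cc1 | starting material
25 | TBS 4-(TBSO)benzoate | CC(C)(C)[Si](C)(C)OC(=O)c1ccc(O[Si](C)(C)C(C)(C)C)cc1 | intermediate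
26 | 4-(TBSO)benzoyl chloride | ClC(=O)c1ccc(O[Si](C)(C)C(C)(C)C)cc1 | intermediate
27 | 4-(TBSO)benzoyl triflate | O=C(OS(=O)(=O)C(F)(F)F)c1ccc(O[Si](C)(C)C(C)(C)C)cc1 | intermediate
28 | C4 aroate, C6 TES ether, 9-ketone | C[C@@H]1C[C@H](O[Si](CC)(CC)CC)[C@@H]2[C@](C)(CC[C@@]2(OC(=O)c3ccc(O[Si](C)(C)C(C)(C)C)cc3)C(C)C)CC1=O | intermediate
29 | C8=C9 TMS enol ether of 28 | CC=1C[C@H](O[Si](CC)(CC)CC)[C@@H]2[C@](C)(CC[C@@]2(OC(=O)c3ccc(O[Si](C)(C)C(C)(C)C)cc3)C(C)C)CC=1O[Si](C)(C)C | intermediate
30 | bis-silylated target | CC1=C[C@H](O[Si](CC)(CC)CC)[C@@H]2[C@](C)(CC[C@@]2(OC(=O)c3ccc(O[Si](C)(C)C(C)(C)C)cc3)C(C)C)CC1=O | intermediate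
31 | CNP0153637.1 | CC1=C[C@H](O)[C@@H]2[C@](C)(CC[C@@]2(OC(=O)c2ccc(O)cc2)C(C)C)CC1=O | target

Total step count: 19. Longest linear sequence: 17 (steps 1–13 and 16–19).

**Steps most likely to fail**

Step 11 (labelled). The samarium enolate may be protonated or undergo retro-aldol cleavage before it adds. The enone may be reduced in competition. The fold at C1 may be poorly selective. The fallback uses known reactions one at a time, sets out from 18 and returns at 21. Compound 18 is reduced with SmI2 in THF/MeOH at −90 °C, where the enolate is protonated as it forms, to the ten-membered β-hydroxy dione F1. The tertiary hydroxyl is capped with N-(trimethylsilyl)imidazole to give the silyl ether F2. Catalytic KOt-Bu in t-BuOH/THF equilibrates the enolates, of which only the C5 enolate has a 5-exo path to C1, and the transannular Michael addition gives the bicyclic silyl ether F3. TBAF/AcOH then frees 21.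

Step 6 (key step). Silyl transfer from the enol ether to the alkoxide, heterolytic fragmentation of the C4–C9 bond, or a slow shift caused by the donor-substituted terminus could erode yield or the fidelity of chirality transfer. The fallback replaces the anionic process by a charge-neutral one, sets out from 11 and returns at 14. Compound 11 is silylated (TMSOTf, 2,6-lutidine) to the bis-silyl ether F4. Thermolysis at about 200 °C in degassed decalin (siloxy-Cope rearrangement) gives the ten-membered silyl dienol ether F5. Aqueous citric acid in THF hydrolyses only the enol silane and gives 14.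

Step 9. An unfavourable photostationary state or photodeconjugation through the dienol could starve the route of the ring-trans enone. The fallback replaces light by a reduce-and-reoxidise sequence, sets out from 14 and returns at 17.
- RhCl(PPh3)3-catalysed 1,4-hydrosilylation of 14 with Et3SiH gives the C9=C10 triethylsilyl enol ether F6 (C1 epimers).
- Saegusa–Ito oxidation with Pd(OAc)2, in which syn β-hydride elimination from the equilibrating palladium enolate of a ten-membered ring favours the ring carbons anti, gives the ring-trans enone silyl ether F7.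
- TBAF/AcOH gives the ring-trans enone allylic alcohol F8.
- VO(acac)2/t-BuOOH epoxidation as in step 8 gives 17.

**Further compounds**
F1 | step 11 | ten-membered β-hydroxy dione (ring-trans enone) | C[C@@H]1CC(=O)C[C@](O)(C(C)C)CC/C(C)=C/C1=O
F2 | step 11 | C4 trimethylsilyl ether of F1 | C[C@@H]1CC(=O)C[C@](O[Si](C)(C)C)(C(C)C)CC/C(C)=C/C1=O
F3 | step 11 | C4 trimethylsilyl ether of 21 | C[C@@H]1CC(=O)[C@@H]2[C@](C)(CC[C@@]2(O[Si](C)(C)C)C(C)C)CC1=O
F4 | step 6 | C9 trimethylsilyl ether of 11 | CC1=C[C@@](O[Si](C)(C)C)(C(C)=C)[C@](/C=C/O[Si](C)(C)C(C)(C)C)(C(C)C)CC1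
F5 | step 6 | ten-membered C8=C9 trimethylsilyl dienol ether | CC=1C[C@H](O[Si](C)(C)C(C)(C)C)/C=C(C(C)C)\CC/C(C)=C\C=1O[Si](C)(C)C
F6 | step 9 | C9=C10 triethylsilyl enol ether (C1 epimers) | C[C@@H]1C[C@H](O[Si](C)(C)C(C)(C)C)/C=C(C(C)C)\CCC(C)C=C1O[Si](CC)(CC)CC
F7 | step 9 | ring-trans enone isomer of 14 | C[C@@H]1C[C@H](O[Si](C)(C)C(C)(C)C)/C=C(C(C)C)\CC/C(C)=C/C1=O
F8 | step 9 | ring-trans enone isomer of 15 | C[C@@H]1C[C@H](O)/C=C(C(C)C)\CC/C(C)=C/C1=O
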